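**Retrosynthetic overview**
1. Lupulone 14 ⇒ three C-prenylations of phlorisovalerophenone 10 with prenyl bromide 11; the third is dearomatising and creates the gem-diprenyl carbon.
2. 10 ⇒ one-pot alkene hydrogenation and O-debenzylation of enone 9 ⇒ dehydration of β-hydroxy ketone 7.
3. Key C–C disconnection: 7 ⇒ intermolecular aldol addition of the lithium enolate of protected phloroacetophenone 3 to acetone 4 (forms the CH2–C(CH3)2 bond of the isovaleryl chain).
4. 3 ⇒ 2',4',6'-trihydroxyacetophenone 1 + benzyl bromide 2.
5. Rings: none is formed; the six-membered carbocycle enters as the benzene ring of 1 and is dearomatised to the cyclohexadienone in the last step.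

Assumption: lupulone has no stereocentre and no stereogenic double bond (the SMILES carries no descriptors), so the target is the achiral compound, drawn as the given dienol tautomer; no step needs stereocontrol.

**Route**

Step 1
Reactants: 1 2',4',6'-trihydroxyacetophenone; 2 benzyl bromide
Product: 3 1-[2,4,6-tris(benzyloxy)phenyl]ethan-1-one
Conditions: BnBr (3.6 equiv), K2CO3 (4.5 equiv), DMF, 70 °C, 16 h
Reagents that add atoms: benzyl bromide, BrCc1ccccc1
Why: Williamson ether synthesis in which K2CO3 in a dipolar aprotic solvent gives phenoxides that O-alkylate with the benzylic bromide, heat and excess reagent carrying the hydrogen-bonded ortho hydroxyl through as well; no stereocentre is formed.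

Step 2
Reactants: 3 1-[2,4,6-tris(benzyloxy)phenyl]ethan-1-one; 4 acetone
Product: 7 3-hydroxy-3-methyl-1-[2,4,6-tris(benzyloxy)phenyl]butan-1-one, via lithium enolate 5 (not isolated), via lithium aldolate 6 (not isolated)
Conditions: LiN(iPr)2 (LDA, commercial solution, 1.15 equiv), THF, −78 °C, 45 min; acetone (3 equiv), −78 °C, 30 min; sat. aq. NH4Cl at −78 °C
Reagents that add atoms: acetone, CC(C)=O
Why: Directed intermolecular aldol addition in which the acetyl CH3, the only enolisable position, is deprotonated irreversibly and the preformed lithium enolate adds to the acetone carbonyl faster than it exchanges protons, the cold quench preventing retro-aldol; the new carbinol carbon carries two methyl groups, so no stereocentre arises.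

Step 3
Reactants: 7 3-hydroxy-3-methyl-1-[2,4,6-tris(benzyloxy)phenyl]butan-1-one
Product: 9 3-methyl-1-[2,4,6-tris(benzyloxy)phenyl]but-2-en-1-one, via tertiary mesylate 8 (not isolated)
Conditions: MsCl (2 equiv), Et3N (5 equiv), DMAP (cat.), CH2Cl2, 0 °C → rt
Reagents that add atoms: none
Why: Aldol dehydration by mesylation and E1cB elimination, the tertiary alcohol being sulfonylated and Et3N removing the acidic α-proton to expel mesylate and give the conjugated enone; the alkene carries two identical methyl groups (no geometry), and any β,γ-isomer converges in step 4.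

Step 4
Reactants: 9 3-methyl-1-[2,4,6-tris(benzyloxy)phenyl]but-2-en-1-one
Product: 10 phlorisovalerophenone (3-methyl-1-(2,4,6-trihydroxyphenyl)butan-1-one)
Conditions: H2 (1 atm), 10% Pd/C, EtOAc–MeOH (1:1), rt; stop after uptake of 4 equiv H2
Reagents that add atoms: none
Why: Catalytic hydrogenation and hydrogenolysis in one operation, Pd/C saturating the trisubstituted enone C=C and cleaving the three benzylic C–O bonds while the electron-rich, hydrogen-bonded aryl ketone survives at 1 atm; no stereocentre is formed.

Step 5
Reactants: 10 phlorisovalerophenone; 11 prenyl bromide (1-bromo-3-methylbut-2-ene)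
Product: 14 lupulone, via 3-prenylphlorisovalerophenone 12 (not isolated), via 4-deoxyhumulone 13 (not isolated)
Conditions: prenyl bromide (3.1 equiv), 10% aq. KOH (3.3 equiv), 0 °C, N2, dark, 2 h; then 2 M HCl; chromatography and crystallisation from hexane
Reagents that add atoms: prenyl bromide, CC(C)=CCBr
Why: Threefold SN2 C-alkylation of the ambident acylphloroglucinol enolate, favoured over O-alkylation in water and occurring at the primary terminus of the allylic bromide (linear prenyl groups), the third alkylation taking place at an already prenylated carbon because the dearomatised β-triketone remains a stabilised enolate; the new quaternary carbon bears two identical prenyl groups, so it is not a stereocentre.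

A moderate yield is expected in step 5 (roughly 30–40% by analogy with related dearomative prenylations), with di-, tetra- and O-prenylated by-products removed in the purification.

**Compound list**
1 | 2',4',6'-trihydroxyacetophenone (1-(2,4,6-trihydroxyphenyl)ethan-1-one) | CC(=O)c1c(O)cc(O)cc1O | starting material
2 | benzyl bromide | BrCc1ccccc1 | starting material
3 | 1-[2,4,6-tris(benzyloxy)phenyl]ethan-1-one | CC(=O)c1c(OCc2ccccc2)cc(OCc2ccccc2)cc1OCc1ccccc1 | intermediate
4 | acetone | CC(C)=O | starting material
5 | lithium enolate of 3 (lithium 1-[2,4,6-tris(benzyloxy)phenyl]ethenolate) | [Li]OC(=C)c1c(OCc2ccccc2)cc(OCc2ccccc2)cc1OCc1ccccc1 | intermediate (not isolated)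
6 | lithium aldolate (lithium alkoxide of 7) | [Li]OC(C)(C)CC(=O)c1c(OCc2ccccc2)cc(OCc2ccccc2)cc1OCc1ccccc1 | intermediate (not isolated)
7 | 3-hydroxy-3-methyl-1-[2,4,6-tris(benzyloxy)phenyl]butan-1-one | CC(C)(O)CC(=O)c1c(OCc2ccccc2)cc(OCc2ccccc2)cc1OCc1ccccc1 | intermediate
8 | tertiary mesylate (2-methyl-4-oxo-4-[2,4,6-tris(benzyloxy)phenyl]butan-2-yl methanesulfonate) | CC(C)(OS(C)(=O)=O)CC(=O)c1c(OCc2ccccc2)cc(OCc2ccccc2)cc1OCc1ccccc1 | intermediate (not isolated)
9 | 3-methyl-1-[2,4,6-tris(benzyloxy)phenyl]but-2-en-1-one | CC(C)=CC(=O)c1c(OCc2ccccc2)cc(OCc2ccccc2)cc1OCc1ccccc1 | intermediate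
10 | phlorisovalerophenone (3-methyl-1-(2,4,6-trihydroxyphenyl)butan-1-one) | CC(C)CC(=O)c1c(O)cc(O)cc1O | intermediate
11 | prenyl bromide (1-bromo-3-methylbut-2-ene) | CC(C)=CCBr | starting material
12 | 3-prenylphlorisovalerophenone (3-methyl-1-[2,4,6-trihydroxy-3-(3-methylbut-2-en-1-yl)phenyl]butan-1-one) | CC(C)CC(=O)c1c(O)cc(O)c(CC=C(C)C)c1O | intermediate (not isolated)
13 | 4-deoxyhumulone (3-methyl-1-[2,4,6-trihydroxy-3,5-bis(3-methylbut-2-en-1-yl)phenyl]butan-1-one) | CC(C)CC(=O)c1c(O)c(CC=C(C)C)c(O)c(CC=C(C)C)c1O | intermediate (not isolated)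
14 | lupulone (3,5-dihydroxy-4-(3-methylbutanoyl)-2,6,6-tris(3-methylbut-2-en-1-yl)cyclohexa-2,4-dien-1-one, achiral) | CC(C)=CCC1=C(O)C(C(=O)CC(C)C)=C(O)C(CC=C(C)C)(CC=C(C)C)C1=O | target

**Totals**
Total step count: 5. Longest linear sequence: 5 steps (1 → 3 → 7 → 9 → 10 → 14).

**Steps most likely to fail, with fallbacks**

Step 5 (triprenylation; over- and under-alkylation, O-prenylation, air oxidation of the product). The fallback sets out from 10 and separates ring prenylation from the dearomatising step. Acid-mediated Friedel–Crafts C-prenylation of 10 with 2-methylbut-3-en-2-ol (2.2 equiv) and BF3·OEt2 in dioxane at rt cannot O-alkylate or reach the gem-diprenyl stage. It passes through 12 and gives 4-deoxyhumulone 13, which is now isolated by chromatography; this is where the fallback rejoins the route. A single base-mediated alkylation of 13 with one equivalent of 11 (aq. KOH, 0 °C, N2) then gives 14. No compound outside the list is made.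

Step 1 (incomplete reaction at the hydrogen-bonded hydroxyl, or C-benzylation of the electron-rich ring). The fallback sets out from 1 and changes the protecting group and its removal.
- Me2SO4 and K2CO3 in refluxing acetone give 1-(2,4,6-trimethoxyphenyl)ethan-1-one F1 (also an inexpensive catalogue compound).
- The same aldol addition to 4 (LiN(iPr)2, THF, −78 °C) proceeds through lithium enolate F2 and lithium aldolate F3 to 3-hydroxy-3-methyl-1-(2,4,6-trimethoxyphenyl)butan-1-one F4.
- Catalytic TsOH in toluene at 80 °C, safe with methyl ethers, dehydrates it to 3-methyl-1-(2,4,6-trimethoxyphenyl)but-2-en-1-one F5.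
- H2 over 10% Pd/C gives 3-methyl-1-(2,4,6-trimethoxyphenyl)butan-1-one F6.
- BBr3 (6 equiv, CH2Cl2, −78 °C → rt) cleaves the three aryl methyl ethers and returns to the route at 10.

The benzyl series stays first choice because cleavage of the para methyl ether is the weak point of this variant.

Step 2 (proton transfer to acetone or retro-aldol of the tertiary aldolate). The fallback sets out from 3 and avoids the basic lithium aldolate. Soft enolisation with Me3SiOTf and Et3N (CH2Cl2, 0 °C) gives the silyl enol ether {[1-(2,4,6-tris(benzyloxy)phenyl)ethenyl]oxy}trimethylsilane F7. This is isolated and added to 4 in a Mukaiyama aldol reaction promoted by TiCl4 (CH2Cl2, −78 °C, short reaction time to spare the benzyl ethers). Aqueous work-up returns to the route at 7.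

Further compounds
F1 | step 1 | 1-(2,4,6-trimethoxyphenyl)ethan-1-one | CC(=O)c1c(OC)cc(OC)cc1OC
F2 | step 1 | lithium enolate of F1 (lithium 1-(2,4,6-trimethoxyphenyl)ethenolate) | [Li]OC(=C)c1c(OC)cc(OC)cc1OC
F3 | step 1 | lithium aldolate (lithium alkoxide of F4) | [Li]OC(C)(C)CC(=O)c1c(OC)cc(OC)cc1OC
F4 | step 1 | 3-hydroxy-3-methyl-1-(2,4,6-trimethoxyphenyl)butan-1-one | CC(C)(O)CC(=O)c1c(OC)cc(OC)cc1OC
F5 | step 1 | 3-methyl-1-(2,4,6-trimethoxyphenyl)but-2-en-1-one | CC(C)=CC(=O)c1c(OC)cc(OC)cc1OC
F6 | step 1 | 3-methyl-1-(2,4,6-trimethoxyphenyl)butan-1-one | CC(C)CC(=O)c1c(OC)cc(OC)cc1OC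
F7 | step 2 | {[1-(2,4,6-tris(benzyloxy)phenyl)ethenyl]oxy}trimethylsilane | C=C(O[Si](C)(C)C)c1c(OCc2ccccc2)cc(OCc2ccccc2)cc1OCc1ccccc1
F0 | step 5 | none | none
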